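Slowness is the first thing to measure here, and the flask asked about is Monday's run, followed further. The first-hour constant is the rate constant that gives the reading at one hour when left-handed substrate is lost by a pseudo-first-order law with partner held at its charge. Left-handed product then follows a curve: half of the pair charged, times one minus the exponential of minus constant × partner × time.

| flask | left-handed substrate | right-handed substrate | partner | remark | time |
|---|---|---|---|---|---|
| Monday's | 0.050 M | 0.050 M | 0.10 M | the very flask that is asked about, followed so far |  |
| Saturday's | 0.050 M | 0.050 M | 0.15 M | run made earlier |  |
| flask | 0.050 M | 0.050 M | 0.100 M |  | 8.0 h |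

- Monday's (time / min: left-handed product / %): 8.00: 1.6; 25.0: 6.1; 40.0: 8.7; 60.0: 12.7; 90.0: 16.6
- Saturday's (time / h: left-handed product / %): 1.00: 17.9; 2.50: 32.2; 3.00: 36.0; 5.00: 46.7; 6.00: 51.0

(scatter of a reading: 0.3 percentage points)

- amount of left-handed product in percent of the left-handed substrate and right-handed substrate together charged, at 50 min, 2.5 h, 5.0 h and 8.0 h

- partner is single-handed; left-handed substrate and right-handed substrate are mirror images of each other, charged as a racemate, each of them at the stated concentration
- the earlier runs were read with a standard deviation of 0.3 percentage points
- steps that have been proposed: partner + left-handed substrate -> left-handed product; partner + right-handed substrate -> right-handed product; left-handed substrate <-> right-handed substrate; partner -> decomposition product; partner <-> dormant form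
- the handed part of partner does not stay in what it makes, so the products of the two hands are mirror images too

Monday's 12.7 % at 60.0 min reads 2.93 M⁻¹ h⁻¹, the first-hour constant.

Partner is the first setting. By hand, going from 0.10 M to 0.15 M steepens the curve by that ratio, giving 17.8 % at 1.00 h, and Saturday's run reads 17.9 %.

Time is the second setting. By hand, the curve stays below the 50.0 % of left-handed substrate charged. Yet Saturday's run reads 51.0 % at 6.00 h, above that share, so right-handed substrate is crossing over. The curve gives 46.4 % there, 4.6 percentage points under the reading. At 90.0 min on Monday, however, it gives 17.8 %, 1.2 points over the reading. The correction has opposite signs at these two readings, which come from different flasks and different times.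

My own reckoning for this flask is therefore 10.8 % at 50 min, and at 8.0 h the curve's 45.2 % plus an upward correction.

The forecast, on the ground that “the substrate must racemise”, gives 10.7 %, 24 %, 36 % and 44.5 % at the asked times. Its last value lies below the curve, where mine lies above.

This flask gives 10.8 %, 24.3 %, 36.5 % and 46.4 %, so the forecast stands within its margin.

    partner + left-handed substrate → left-handed product (k = 3.20 M⁻¹ h⁻¹)
    partner + right-handed substrate → right-handed product (k = 0.0640 M⁻¹ h⁻¹)
    left-handed substrate ⇌ right-handed substrate (k = 0.150 h⁻¹)
    partner → decomposition product (k = 2.80 × 10⁻⁴ h⁻¹)
    partner ⇌ dormant form (K = 0.180, k = 0.0820 h⁻¹)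

The number at 8.0 h is 46.4 %, and partner then stands at 43.4 % of its own charge in this flask. The first-hour constant gave 10.8 % at 50 min, where this flask has 10.8 %. At 8.0 h its curve lies 1.2 points under this flask. That nearness holds for left-handed product: the curve leaves 4.80 % of left-handed substrate, and this flask holds 19.9 %.

(The runs come from a simulation from invented constants, noise included.)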